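The readings are simulated with made-up constants, and the scatter is random.

A closed flask cannot lose material, yet at the end of the south run target and starting material add up to 58.2% of the charge. The gap of 41.8% stands beside a loading of 40 mol%, so I read the free catalyst as a reagent that takes starting material one for one. In the colder north-west run the gap is 29.2% beside 20 mol%, which is more than that loading, so something further is unseen there, which I leave out.

| setting | north-west | south | theta | gamma | epsilon |
|---|---|---|---|---|---|
| starting material | 2.7 M | 1.9 M | 1.9 M | 1.9 M | 1.9 M |
| free catalyst | 20 mol% | 40 mol% | 20 mol% | 20 mol% | 20 mol% |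
| temperature | 12 °C | 29 °C | 35 °C | 20 °C | 5 °C |
| remark | run made earlier | run made earlier |  |  |  |
| time |  |  | 6.0 h | 6.0 h | 6.0 h |

| run | time / h | target / % | starting material / % |
|---|---|---|---|
| north-west | 6.00 | 41.3 | 34.7 |
| north-west | 12.0 | 42.2 | 30.7 |
| north-west | 15.0 | 41.6 | 30.5 |
| north-west | 25.0 | 41.7 | 29.1 |
| south | 0.500 | 37.0 | 46.9 |
| south | 1.33 | 35.4 | 38.8 |
| south | 3.00 | 31.1 | 34.4 |
| south | 8.00 | 27.7 | 30.5 |

(scatter of a reading: 0.3 percentage points)

* the flask with the highest amount of target, in percent of the starting material charged ("all alike" if they lie within 1.5 percentage points) (theta / gamma / epsilon / all alike)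
* final target, as a percentage of the starting material charged, in theta
* final target, as a percentage of the starting material charged, in gamma
* final target, as a percentage of the starting material charged, in epsilon



Now turn the settings one at a time. Take the loading first: by hand, more catalyst takes more of the charge, so the south run keeps a pool of 60.0%, while your flasks at 20 mol% keep 80.0%.

I let temperature share out that pool, and I put the change in the ratio below on temperature, although the two runs differ in charge and loading too. The last target over starting material reads 1.43 at 12 °C and 0.908 at 29 °C. Carried geometrically along the temperature, this ratio becomes 0.773 in theta, 1.16 in gamma and 1.73 in epsilon. My ceiling of target is the part of the pool that this ratio puts on the target side. It comes to 34.9% in theta, 43.0% in gamma and 50.7% in epsilon.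

Time says whether a flask gets there. Epsilon has less c(free catalyst) than the north-west run, 0.380 M against 0.540 M, and it is colder. So I put epsilon well under its ceiling without a number, theta near its ceiling, and gamma in front, its ceiling being higher than theta's.

The forecast said gamma, with 26% in theta, 37% in gamma and 33% in epsilon, on the ground of “a third, unseen sink that is favoured by heat”. For theta my figure stands above the forecast's.

The flasks give 33.9% in theta, 40.5% in gamma and 33.8% in epsilon, so gamma leads.

    starting material + free catalyst ⇌ target + free catalyst, rate k1*[starting material]*[free catalyst] forward; the back reaction follows from the equilibrium constant (K = 1.70, k = 1.19 × 10⁻⁴ L mol⁻¹ s⁻¹, Ea = 65.0 kJ mol⁻¹, ΔH = −20.0 kJ mol⁻¹)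
    starting material + free catalyst ⇌ isomer of the product + free catalyst, rate k2*[starting material]*[free catalyst] forward; the back reaction follows from the equilibrium constant (K = 0.550, k = 9.74 × 10⁻⁵ L mol⁻¹ s⁻¹, Ea = 75.0 kJ mol⁻¹, ΔH = −56.0 kJ mol⁻¹)
    starting material + free catalyst → spent catalyst (k = 2.29 × 10⁻⁵ L mol⁻¹ s⁻¹, Ea = 61.0 kJ mol⁻¹)
    (constants at 5 °C)

The forecast's theta is close to what you get by taking over the south run's last reading, 27.7%, from a flask with twice the loading. In theta, half of the turnover to target up to 6.00 h is done by 0.102 h, whereas the half-life of starting material by the spent-catalyst step alone is 2.0 h at 0.102 h, and the ceiling of 34.9% stands close to the result. In the neighbour at 10 °C, otherwise theta, the ceiling is 48.2%. The computed flask holds less target than that, 38.3%, with free catalyst still at 46.7% of its charge.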